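An easy step opens the west flask, the one asked about: its first two readings lie one equal time step apart, so the second gain over the first reads as the part of starting material that survives a step, 33.0%.

| setting | west | north | flask |
|---|---|---|---|
| starting material | 0.27 M | 0.54 M | 0.27 M |
| remark | the very flask that is asked about, followed so far | run made earlier |  |
| time |  |  | 15 d |

| west: time / d | west: target / % | north: time / d | north: target / % |
|---|---|---|---|
| 0.0625 | 27.9 | 0.0625 | 27.0 |
| 0.125 | 37.1 | 0.125 | 33.3 |
| 0.250 | 39.2 | 0.333 | 38.7 |
| 0.417 | 40.0 | 0.625 | 36.1 |
| 0.833 | 38.0 | 1.25 | 34.4 |
| 1.67 | 37.6 | 3.00 | 34.7 |
| 3.00 | 39.1 | 6.00 | 34.6 |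

(scatter of a reading: 1 percentage point)

- the analysis behind the earlier runs scatters by 1 percentage point, standard deviation

- time up to 15 d at which target stands highest
- the amount of target, in percent of the starting material charged, at that time

How fast does [starting material] fall? Taken as first-order, that survival gives a half-life of 0.0390 d, and the same readings put the target made, with nothing lost, at 41.6% of the charge.

How fast does target go afterwards? West reads 40.0% at 0.417 d and 38.0% at 0.833 d, a loss of 0.0481 d⁻¹ as a fraction of the charge, and each of these two readings scatters by 1 percentage point.

When does feed meet loss? The feed of target starts at 7.39 d⁻¹, far above the loss, and shrinks with [starting material]. In this reckoning of the west flask, target stands highest at the crossing share 0.651%, the part of the charge of starting material left when feed equals loss. The reckoning reaches it after 0.284 d, and a loss misread by a factor of 2 moves this time by one half-life.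

The forecast differs in time: it expects “a shallow maximum” of 39.5% (38.5% to 41%) near 0.35 d (0.2 d to 0.6 d).

The simulation puts the highest target in the flask at 0.270 d, with 39.1% of the charge.

    starting material → target (k = 0.320 h⁻¹)
    starting material → side product A (k = 0.430 h⁻¹)
    starting material + target → side product B (k = 0.190 L mol⁻¹ h⁻¹)
    target ⇌ isomer of the product (K = 0.120, k = 0.00740 h⁻¹)

At that time the flask still holds 0.697% of starting material. The crossing time 0.284 d lies 0.0140 d after the peak, less than one half-life of 0.0390 d, and the crossing share of 0.651% stands against that 0.697% of starting material left at the peak.

(All runs were computed with made-up constants; the scatter is artificial.)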